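**Retrosynthetic overview**
- Target 17 ⇒ ring-closing metathesis (C6=C7) of the allyl/methallyl diene 16. The seven-membered ring is closed last, on a cyclopentanone that derives from 3-methylcyclopent-2-enone.
- 16 ⇒ anisoylation (acid chloride 15 from anisole) of diol 12 ⇒ chelation-controlled methallylation of β-hydroxy aldehyde 11 (sets C4).
- 11/9 ⇒ key step: three-component radical carbo-allylation of enone 5. A dimethoxymethyl radical (from selenide 7) adds to the β-carbon and the resulting α-keto radical is allylated (sets C3a and the quaternary C8a).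
- 5 ⇒ allylic oxidation of tertiary allylic alcohol 3 ⇒ catalytic enantioselective isopropyl addition to enone 1 (sets C3, which steers all later centres).

Assumption: the target is numbered as in azulene (C1 ketone, C3 carbinol, C3a/C8a ring fusion, C4 ester carbon, C6=C7 alkene); equivalents and selectivities are estimates, not measured values.

**Step 1**
Reactants: 1 3-methylcyclopent-2-en-1-one; 2 diisopropylzinc
Product: 3 (1R)-3-methyl-1-(propan-2-yl)cyclopent-2-en-1-ol
Conditions: 2 (1.6 equiv), Ti(OiPr)4 (1.2 equiv), trans-cyclohexane-1,2-diamine bis(2-hydroxycamphor-10-sulfonamide) ligand (10 mol %, enantiomer chosen for the R product), toluene, rt; aq. NH4Cl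
Reagents that add atoms: none
Why: Proposed new method: a chiral titanium bis(sulfonamide)-diolate delivers the isopropyl group to one face of the carbonyl in a 1,2-addition (the β-methyl group disfavours 1,4-addition), which sets C1 as R; closest known reaction type: the titanium/bis(sulfonamide)-diol-catalysed enantioselective 1,2-addition of Me2Zn and Et2Zn to cyclic enones.

**Step 2**
Reactants: 3 (1R)-3-methyl-1-(propan-2-yl)cyclopent-2-en-1-ol
Product: 5 (4R)-4-hydroxy-2-methyl-4-(propan-2-yl)cyclopent-2-en-1-one, via allylic tert-butyl peroxide 4 (not isolated)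
Conditions: Rh2(cap)4 (1 mol %), t-BuOOH (5 equiv), K2CO3 (0.5 equiv), CH2Cl2, rt
Reagents that add atoms: tert-butyl hydroperoxide, CC(C)(C)OO
Why: Dirhodium caprolactamate/t-BuOOH allylic oxidation abstracts hydrogen from the only allylic ring CH2, the allyl radical is peroxidised at that unhindered terminus rather than next to the quaternary carbinol, and the peroxide collapses to the enone without touching the carbinol stereocentre.

**Step 3**
Reactants: 6 trimethyl orthoformate
Product: 7 (dimethoxymethyl)(phenyl)selane
Conditions: PhSeH (1 equiv), 6 (10 equiv, as solvent), BF3·OEt2 (5 mol %), 0 °C → rt, MeOH removed; distil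
Reagents that add atoms: benzeneselenol, [SeH]c1ccccc1
Why: Acid-catalysed orthoester exchange through the dimethoxycarbenium ion replaces one methoxy group by the soft selenol (excess orthoformate stops it at mono-exchange, as in the known tris-selenation of orthoformates), giving a formyl-radical precursor.

**Step 4 (key step)**
Reactants: 5 (4R)-4-hydroxy-2-methyl-4-(propan-2-yl)cyclopent-2-en-1-one; 7 (dimethoxymethyl)(phenyl)selane; 8 allyltrimethylstannane
Product: 9 (2R,3R,4R)-3-(dimethoxymethyl)-4-hydroxy-2-methyl-4-(propan-2-yl)-2-(prop-2-en-1-yl)cyclopentan-1-one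
Conditions: 7 (2 equiv), 8 (3 equiv), AIBN (0.2 equiv), PhH, 80 °C
Reagents that add atoms: none
Why: Proposed new method: Me3Sn• abstracts PhSe from 7 to give the small, nucleophilic dimethoxymethyl radical, which adds to the electron-poor β-carbon C3 of 5 anti to the isopropyl group (syn to OH), and the resulting electrophilic tertiary α-keto radical at C2 is captured by electron-rich 8 anti to the new C3 substituent (SH2′, releasing Me3Sn• to carry the chain), so both C–C bonds, the C3 centre and the quaternary C2 centre are set in one polarity-matched chain; closest known reaction type: three-component radical conjugate addition/Keck allylation of enones with alkyl halides and allylstannanes.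

**Step 5**
Reactants: 9 (2R,3R,4R)-3-(dimethoxymethyl)-4-hydroxy-2-methyl-4-(propan-2-yl)-2-(prop-2-en-1-yl)cyclopentan-1-one; 10 3-bromo-2-methylprop-1-ene
Product: 12 (2R,3S,4R)-4-hydroxy-3-[(1S)-1-hydroxy-3-methylbut-3-en-1-yl]-2-methyl-4-(propan-2-yl)-2-(prop-2-en-1-yl)cyclopentan-1-one, via aldehyde 11 (not isolated)
Conditions: 1 M HCl, THF/H2O (3:1), rt; then 10 (3 equiv), In powder (2 equiv), rt
Reagents that add atoms: water, O
Why: Mild acid unmasks the aldehyde, and the Barbier-type indium allylation then runs through a chelate of trivalent indium with the cis tertiary hydroxyl and the aldehyde, so that the methallyl group attacks the convex face of this cis-fused chelate (anti to C2 of the ring) and gives the (1S)-carbinol, with the hindered ketone untouched.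

**Step 6**
Reactants: 13 anisole; 14 oxalyl chloride
Product: 15 4-methoxybenzoyl chloride
Conditions: 14 (2 equiv), AlCl3 (1.1 equiv), CH2Cl2, 0 °C, 13 added last; distil
Reagents that add atoms: none
Why: Friedel–Crafts chlorocarbonylation: oxalyl chloride/AlCl3 loses CO to give the chlorocarbonyl cation, which attacks anisole para to the methoxy group, and the deactivated acid chloride does not react further when anisole is the limiting, last-added component.

**Step 7**
Reactants: 12 (2R,3S,4R)-4-hydroxy-3-[(1S)-1-hydroxy-3-methylbut-3-en-1-yl]-2-methyl-4-(propan-2-yl)-2-(prop-2-en-1-yl)cyclopentan-1-one; 15 4-methoxybenzoyl chloride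
Product: 16 (1S)-1-[(1S,2R,5R)-5-hydroxy-2-methyl-3-oxo-5-(propan-2-yl)-2-(prop-2-en-1-yl)cyclopentyl]-3-methylbut-3-en-1-yl 4-methoxybenzoate
Conditions: 15 (1.5 equiv), Et3N (3 equiv), DMAP (0.2 equiv), CH2Cl2, 0 °C → rt
Reagents that add atoms: none
Why: DMAP-catalysed acylation (Steglich-type acyl transfer) esterifies the secondary hydroxyl selectively over the tertiary one, and no stereocentre is touched.

**Step 8**
Reactants: 16 (1S)-1-[(1S,2R,5R)-5-hydroxy-2-methyl-3-oxo-5-(propan-2-yl)-2-(prop-2-en-1-yl)cyclopentyl]-3-methylbut-3-en-1-yl 4-methoxybenzoate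
Product: 17 (3R,3aS,4S,8aR)-3-hydroxy-6,8a-dimethyl-1-oxo-3-(propan-2-yl)-1,2,3,3a,4,5,8,8a-octahydroazulen-4-yl 4-methoxybenzoate
Conditions: second-generation Hoveyda–Grubbs catalyst (5 mol %), toluene (5 mM), 80 °C
Reagents that add atoms: none
Why: Ring-closing metathesis of the allyl group (on the quaternary carbon) with the methallyl group (on the carbinol side chain), which are trans on the cyclopentane, closes the trans-fused cycloheptene with the trisubstituted C6=C7 alkene and releases ethene, and no stereocentre is touched.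

**Compound list**
1 | 3-methylcyclopent-2-en-1-one | CC1=CC(=O)CC1 | starting material
2 | diisopropylzinc | CC(C)[Zn]C(C)C | starting material
3 | (1R)-3-methyl-1-(propan-2-yl)cyclopent-2-en-1-ol | CC1=C[C@@](O)(CC1)C(C)C | intermediate
4 | (1R)-4-(tert-butylperoxy)-3-methyl-1-(propan-2-yl)cyclopent-2-en-1-ol (C4 epimers) | CC1=C[C@@](O)(CC1OOC(C)(C)C)C(C)C | intermediate (not isolated)
5 | (4R)-4-hydroxy-2-methyl-4-(propan-2-yl)cyclopent-2-en-1-one | CC1=C[C@@](O)(CC1=O)C(C)C | intermediate
6 | trimethyl orthoformate | COC(OC)OC | starting material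
7 | (dimethoxymethyl)(phenyl)selane | COC(OC)[Se]c1ccccc1 | intermediate
8 | allyltrimethylstannane | C=CC[Sn](C)(C)C | starting material
9 | (2R,3R,4R)-3-(dimethoxymethyl)-4-hydroxy-2-methyl-4-(propan-2-yl)-2-(prop-2-en-1-yl)cyclopentan-1-one | COC(OC)[C@@H]1[C@@](C)(CC=C)C(=O)C[C@@]1(O)C(C)C | intermediate
10 | 3-bromo-2-methylprop-1-ene | CC(=C)CBr | starting material
11 | (1R,2R,5R)-5-hydroxy-2-methyl-3-oxo-5-(propan-2-yl)-2-(prop-2-en-1-yl)cyclopentane-1-carbaldehyde | O=C[C@@H]1[C@@](C)(CC=C)C(=O)C[C@@]1(O)C(C)C | intermediate (not isolated)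
12 | (2R,3S,4R)-4-hydroxy-3-[(1S)-1-hydroxy-3-methylbut-3-en-1-yl]-2-methyl-4-(propan-2-yl)-2-(prop-2-en-1-yl)cyclopentan-1-one | O[C@@H](CC(C)=C)[C@@H]1[C@@](C)(CC=C)C(=O)C[C@@]1(O)C(C)C | intermediate
13 | anisole | COc1ccccc1 | starting material
14 | oxalyl chloride | ClC(=O)C(Cl)=O | starting material
15 | 4-methoxybenzoyl chloride | COc1ccc(cc1)C(Cl)=O | intermediate
16 | (1S)-1-[(1S,2R,5R)-5-hydroxy-2-methyl-3-oxo-5-(propan-2-yl)-2-(prop-2-en-1-yl)cyclopentyl]-3-methylbut-3-en-1-yl 4-methoxybenzoate | COc1ccc(cc1)C(=O)O[C@@H](CC(C)=C)[C@@H]1[C@@](C)(CC=C)C(=O)C[C@@]1(O)C(C)C | intermediate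
17 | (3R,3aS,4S,8aR)-3-hydroxy-6,8a-dimethyl-1-oxo-3-(propan-2-yl)-1,2,3,3a,4,5,8,8a-octahydroazulen-4-yl 4-methoxybenzoate | COc1ccc(C(=O)O[C@H]2CC(C)=CC[C@@]3(C)C(=O)C[C@@](O)(C(C)C)[C@H]23)cc1 | target

**Totals**
Total step count: 8. Longest linear sequence: 6 (steps 1, 2, 4, 5, 7, 8).

**Steps most likely to fail, with fallbacks**

The key step 4 is the greatest risk. The facial selectivity at C3 rests only on the isopropyl/hydroxyl size difference and a possible hydrogen bond. The β-carbon also sits next to a quaternary centre, and direct allylation of the acetal radical or simple reduction could compete. (Phenylseleno transfer to the α-keto radical is harmless, since that selenide re-enters the chain.) The fallback sets out from 5 and uses a silicon tether, so that the first C–C bond is delivered intramolecularly. The tertiary hydroxyl is silylated with (bromomethyl)chlorodimethylsilane (imidazole, DMF) to give (4R)-4-{[(bromomethyl)dimethylsilyl]oxy}-2-methyl-4-(propan-2-yl)cyclopent-2-en-1-one F1. With 8 and AIBN the tethered α-silyl radical closes 5-exo onto C3, necessarily cis to the oxygen, and the C2 radical is allylated on the convex face (Stork–Nishiyama cyclisation/Keck allylation). This gives (3aR,4R,6aR)-2,2,4-trimethyl-6a-(propan-2-yl)-4-(prop-2-en-1-yl)hexahydro-5H-cyclopenta[d][1,2]oxasilol-5-one F2. Tamao–Fleming oxidation (H2O2, KF, KHCO3) gives (2R,3S,4R)-4-hydroxy-3-(hydroxymethyl)-2-methyl-4-(propan-2-yl)-2-(prop-2-en-1-yl)cyclopentan-1-one F3. TEMPO/PhI(OAc)2 oxidation of its primary alcohol comes back to the route at aldehyde 11, which is methallylated with indium as in step 5.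

Step 1 is the second risk. A secondary dialkylzinc may give lower enantioselectivity than Me2Zn or Et2Zn and may reduce the ketone by β-hydride transfer. The fallback sets out from 1 and builds the carbinol stereospecifically. CBS reduction ((R)-Me-CBS, BH3·SMe2) gives (1S)-3-methylcyclopent-2-en-1-ol F4. N,N-diisopropylcarbamoyl chloride gives (1S)-3-methylcyclopent-2-en-1-yl N,N-di(propan-2-yl)carbamate F5. Lithiation (s-BuLi, TMEDA, Et2O, −78 °C), borylation with isopropylboronic acid pinacol ester and 1,2-metallate rearrangement on warming give 2-[(1S)-3-methyl-1-(propan-2-yl)cyclopent-2-en-1-yl]-4,4,5,5-tetramethyl-1,3,2-dioxaborolane F6. H2O2/NaOH oxidation with retention comes back to the route at 3.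

Step 2 is the third risk. The allyl radical could be oxidised at the terminus next to the carbinol (giving the transposed enone), the methyl group could be attacked, and the tertiary allylic alcohol is sensitive to acid. The fallback sets out from 3 and replaces the radical peroxidation by an ene/[2,3]-sigmatropic sequence that cannot transpose. SeO2 (cat.)/t-BuOOH in CH2Cl2 hydroxylates the ring CH2 to give (1R)-3-methyl-1-(propan-2-yl)cyclopent-2-ene-1,4-diol F7 (C4 epimers). MnO2 oxidation of the secondary allylic alcohol comes back to the route at 5.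

**Further compounds**
F1 | step 4 | (4R)-4-{[(bromomethyl)dimethylsilyl]oxy}-2-methyl-4-(propan-2-yl)cyclopent-2-en-1-one | CC1=C[C@@](O[Si](C)(C)CBr)(CC1=O)C(C)C
F2 | step 4 | (3aR,4R,6aR)-2,2,4-trimethyl-6a-(propan-2-yl)-4-(prop-2-en-1-yl)hexahydro-5H-cyclopenta[d][1,2]oxasilol-5-one | C[Si]1(C)C[C@@H]2[C@@](C)(CC=C)C(=O)C[C@@]2(O1)C(C)C
F3 | step 4 | (2R,3S,4R)-4-hydroxy-3-(hydroxymethyl)-2-methyl-4-(propan-2-yl)-2-(prop-2-en-1-yl)cyclopentan-1-one | OC[C@@H]1[C@@](C)(CC=C)C(=O)C[C@@]1(O)C(C)C
F4 | step 1 | (1S)-3-methylcyclopent-2-en-1-ol | O[C@@H]1C=C(C)CC1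
F5 | step 1 | (1S)-3-methylcyclopent-2-en-1-yl N,N-di(propan-2-yl)carbamate | CC(C)N(C(C)C)C(=O)O[C@@H]1C=C(C)CC1
F6 | step 1 | 2-[(1S)-3-methyl-1-(propan-2-yl)cyclopent-2-en-1-yl]-4,4,5,5-tetramethyl-1,3,2-dioxaborolane | CC1=C[C@@](B2OC(C)(C)C(C)(C)O2)(CC1)C(C)C
F7 | step 2 | (1R)-3-methyl-1-(propan-2-yl)cyclopent-2-ene-1,4-diol (C4 epimers) | CC1=C[C@@](O)(CC1O)C(C)C
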